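## Retrosynthetic overview
Lactone numbering: O-1, C-2 (C=O), C-3, C-4, C-5; the side-chain carbinol carbon is C-7'.

1. Target ⇒ its bis(benzyl ether). The quaternary carbinol C-3 is cut at the C-3–CH2Ar bond, which is made by benzylating an α-oxido lactone enolate on the face away from the C-4 side chain.
2. The α-oxygen comes from enolate oxidation. The C-4 hydrogen comes from an OH-directed hydrogenation of a 4-(aryl-hydroxymethyl)butenolide.
3. Key disconnection: C-4–C-7'. A butenolide β-carbon and an aldehyde carbon, both electrophilic by nature, are joined by making the butenolide its β-chromio derivative (a β-acyl vinyl anion, the sp2 homoenolate). A chiral chromium catalyst sets C-7', and the other two centres are relayed from it.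
4. 4-Bromobutenolide ⇒ tetronic acid. Both aryl units ⇒ O-benzylvanillin and the corresponding benzyl alcohol.
5. Rings: the γ-lactone is bought in with tetronic acid and is never opened, so no ring is formed.

Assumption: the (R)-valinol-derived ligand is taken to give Re-face attack on the aldehyde; this is checked on the first run (Mosher ester), and the antipodal ligand is used if needed.

## Route

Step 1
Reactants: 1 tetronic acid (4-hydroxyfuran-2(5H)-one)
Product: 2 4-bromofuran-2(5H)-one
Conditions: (COBr)2 (1.2 equiv), DMF (cat.), CH2Cl2, 0 °C to rt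
Reagents that add atoms: oxalyl bromide, O=C(Br)C(=O)Br
Why: Vilsmeier-type deoxybromination in which the vinylogous acid OH is activated by the bromoiminium salt and replaced by bromide through addition–elimination, with no stereocentre involved.

Step 2
Reactants: 2 4-bromofuran-2(5H)-one; 3 4-(benzyloxy)-3-methoxybenzaldehyde (O-benzylvanillin)
Product: 5 (S)-4-{[4-(benzyloxy)-3-methoxyphenyl](hydroxy)methyl}furan-2(5H)-one, via alkenylchromium dichloride 4 (not isolated)
Conditions: CrCl2 (10 mol %), (R)-N-[2-(4-isopropyl-4,5-dihydrooxazol-2-yl)-6-methylphenyl]methanesulfonamide (12 mol %), 1,8-bis(dimethylamino)naphthalene (12 mol %), NiCl2(2,9-dimethyl-1,10-phenanthroline) (2 mol %), Mn (2 equiv), Cp2ZrCl2 (1.1 equiv), LiCl (2 equiv), MeCN, rt; aq. NaHCO3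
Reagents that add atoms: none
Why: Catalytic asymmetric Nozaki–Hiyama–Kishi coupling in which zerovalent nickel inserts into the C–Br bond and passes the alkenyl group to chromium, so the normally electrophilic β-carbon becomes the nucleophile 4, which adds to the Re face of 3 inside the chiral sulfonamide–chromium complex and sets C-7' (S by CIP here because the butenolide carbon outranks the aryl carbon, the same spatial arrangement as R in 6 to 13), while Cp2ZrCl2 releases the chromium alkoxide and Mn returns trivalent to divalent chromium.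

Step 3
Reactants: 5 (S)-4-{[4-(benzyloxy)-3-methoxyphenyl](hydroxy)methyl}furan-2(5H)-one
Product: 6 (R)-4-{(R)-[4-(benzyloxy)-3-methoxyphenyl](hydroxy)methyl}dihydrofuran-2(3H)-one
Conditions: [Rh(nbd)(dppb)]BF4 (5 mol %), H2 (50 bar), CH2Cl2, rt
Reagents that add atoms: none
Why: Hydroxyl-directed homogeneous hydrogenation in which the cationic rhodium binds the OH and the alkene on one face and the aryl group turns away from the ring CH2 in the favoured rotamer (A(1,2) strain, only H in the cis alkene position), so H2 gives the 1,2-anti product as with α-(hydroxyalkyl)acrylates, which is (4R), and the high pressure suppresses allylic alcohol isomerisation while the benzyl ethers survive.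

Step 4
Reactants: 6 (R)-4-{(R)-[4-(benzyloxy)-3-methoxyphenyl](hydroxy)methyl}dihydrofuran-2(3H)-one
Product: 8 (3R,4R)-4-{(R)-[4-(benzyloxy)-3-methoxyphenyl](hydroxy)methyl}-3-hydroxydihydrofuran-2(3H)-one (major 3,4-trans isomer), via dipotassium alkoxide enolate 7 (not isolated)
Conditions: KN(SiMe3)2 (2.3 equiv), THF, −78 °C; 2-(phenylsulfonyl)-3-phenyloxaziridine (1.3 equiv), −78 °C; AcOH
Reagents that add atoms: 2-(phenylsulfonyl)-3-phenyloxaziridine (Davis reagent), O=S(=O)(N1OC1c1ccccc1)c1ccccc1
Why: Davis oxidation of a lactone enolate in which oxygen enters mainly trans to the C-4 side chain, but this C-3 configuration does not matter because the centre becomes planar again in step 6.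

Step 5
Reactants: 9 [4-(benzyloxy)-3-methoxyphenyl]methanol
Product: 10 1-(benzyloxy)-4-(bromomethyl)-2-methoxybenzene
Conditions: PBr3 (0.4 equiv), Et2O, 0 °C; used at once
Reagents that add atoms: phosphorus tribromide, BrP(Br)Br
Why: Bromination of a benzylic alcohol through its phosphite ester by SN2 displacement, with no stereocentre involved.

Step 6
Reactants: 8 (3R,4R)-4-{(R)-[4-(benzyloxy)-3-methoxyphenyl](hydroxy)methyl}-3-hydroxydihydrofuran-2(3H)-one; 10 1-(benzyloxy)-4-(bromomethyl)-2-methoxybenzene
Product: 12 (3S,4R)-3-[4-(benzyloxy)-3-methoxybenzyl]-4-{(R)-[4-(benzyloxy)-3-methoxyphenyl](hydroxy)methyl}-3-hydroxydihydrofuran-2(3H)-one, via trilithium alkoxide enolate 11 (not isolated)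
Conditions: LiN(iPr)2 (3.3 equiv), THF–DMPU, −78 to −40 °C; 10 (1.05 equiv), −78 °C; AcOH at −78 °C
Reagents that add atoms: none
Why: Alkylation of an α-oxido ester enolate (Seebach–Fráter type polyanion) in which C-3 is planar in 11 and the lithium-bridged C-4 side chain blocks one face, so the bromide enters trans to it, leaving OH cis to the side chain and giving (3S), with carbon reacting faster than the alkoxides at −78 °C.

Step 7
Reactants: 12 (3S,4R)-3-[4-(benzyloxy)-3-methoxybenzyl]-4-{(R)-[4-(benzyloxy)-3-methoxyphenyl](hydroxy)methyl}-3-hydroxydihydrofuran-2(3H)-one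
Product: 13 (3S,4R)-3-hydroxy-4-[(R)-hydroxy(4-hydroxy-3-methoxyphenyl)methyl]-3-(4-hydroxy-3-methoxybenzyl)dihydrofuran-2(3H)-one (target)
Conditions: H2 (1 atm), 10% Pd/C, EtOAc, rt, stopped after 2 equiv H2
Reagents that add atoms: none
Why: Hydrogenolysis of aryl benzyl ethers, which is much faster than cleavage of the secondary benzylic alcohol in a neutral aprotic medium, and no acid or base is present that could ionise C-7' or move the lactone, so no stereocentre is touched.

## Compound list
1 | tetronic acid (4-hydroxyfuran-2(5H)-one) | OC1=CC(=O)OC1 | starting material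
2 | 4-bromofuran-2(5H)-one | O=C1C=C(Br)CO1 | intermediate
3 | 4-(benzyloxy)-3-methoxybenzaldehyde | COc1cc(C=O)ccc1OCc1ccccc1 | starting material
4 | (5-oxo-2,5-dihydrofuran-3-yl)chromium dichloride, chiral ligand omitted, not isolated | O=C1C=C([Cr](Cl)Cl)CO1 | intermediate
5 | (S)-4-{[4-(benzyloxy)-3-methoxyphenyl](hydroxy)methyl}furan-2(5H)-one | O=C1C=C(CO1)[C@@H](O)c1ccc(OCc2ccccc2)c(OC)c1 | intermediate
6 | (R)-4-{(R)-[4-(benzyloxy)-3-methoxyphenyl](hydroxy)methyl}dihydrofuran-2(3H)-one | O=C1OC[C@@H](C1)[C@@H](O)c1ccc(OCc2ccccc2)c(OC)c1 | intermediate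
7 | dipotassium salt of 6 (lactone enolate and C-7' alkoxide), not isolated | [K+].[K+].[O-]C1=C[C@H](CO1)[C@@H]([O-])c1ccc(OCc2ccccc2)c(OC)c1 | intermediate
8 | (3R,4R)-4-{(R)-[4-(benzyloxy)-3-methoxyphenyl](hydroxy)methyl}-3-hydroxydihydrofuran-2(3H)-one | O=C1OC[C@@H]([C@H]1O)[C@@H](O)c1ccc(OCc2ccccc2)c(OC)c1 | intermediate
9 | [4-(benzyloxy)-3-methoxyphenyl]methanol | COc1cc(CO)ccc1OCc1ccccc1 | starting material
10 | 1-(benzyloxy)-4-(bromomethyl)-2-methoxybenzene | COc1cc(CBr)ccc1OCc1ccccc1 | intermediate
11 | trilithium salt of 8 (C-3 oxido enolate and C-7' alkoxide), not isolated | [Li+].[Li+].[Li+].[O-]C1=C([O-])[C@H](CO1)[C@@H]([O-])c1ccc(OCc2ccccc2)c(OC)c1 | intermediate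
12 | (3S,4R)-3-[4-(benzyloxy)-3-methoxybenzyl]-4-{(R)-[4-(benzyloxy)-3-methoxyphenyl](hydroxy)methyl}-3-hydroxydihydrofuran-2(3H)-one | COc1cc(C[C@@]2(O)C(=O)OC[C@@H]2[C@@H](O)c2ccc(OCc3ccccc3)c(OC)c2)ccc1OCc1ccccc1 | intermediate
13 | (3S,4R)-3-hydroxy-4-[(R)-hydroxy(4-hydroxy-3-methoxyphenyl)methyl]-3-(4-hydroxy-3-methoxybenzyl)dihydrofuran-2(3H)-one | COc1cc(C[C@@]2(O)C(=O)OC[C@@H]2[C@@H](O)c2ccc(O)c(OC)c2)ccc1O | target

## Step count and risks
Total steps: 7. Longest linear sequence: 6 (steps 1, 2, 3, 4, 6, 7); step 5 is a one-step side branch.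

**Step 2** is the most exposed. An electron-rich aromatic aldehyde and an electron-poor alkenyl bromide may give modest ee, pinacol coupling of 3, or nickel-mediated dimerisation of 2.
- The fallback sets out from 2 (together with 3) and comes back at 5. It keeps the C–C bond construction but moves the stereocontrol to a ketone reduction.
- The ligand-free coupling (CrCl2, 3 equiv, cat. NiCl2, DMF) gives racemic 4-{[4-(benzyloxy)-3-methoxyphenyl](hydroxy)methyl}furan-2(5H)-one F1.
- MnO2 in CH2Cl2 oxidises F1 to 4-[4-(benzyloxy)-3-methoxybenzoyl]furan-2(5H)-one F2.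
- 1,2-Reduction of F2 with (S)-2-methyl-CBS-oxazaborolidine and catecholborane at −78 °C, with the aryl group as the large substituent, returns 5.

**Step 3** is next. The trisubstituted, electron-poor alkene may react slowly, and the rotamer preference may give a poor diastereomer ratio.
- The fallback sets out from 5 and comes back at 6. It replaces substrate direction by reagent control.
- TBSCl and imidazole give the tert-butyldimethylsilyl ether of 5 F3.
- A copper hydride conjugate reduction (Cu(OAc)2, the matched enantiomer of DTBM-SEGPHOS, polymethylhydrosiloxane, t-BuOH, toluene) gives the tert-butyldimethylsilyl ether of 6 F4.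
- Bu4NF buffered with AcOH then gives 6.

**Step 6** is third. The trianion may be poorly soluble, may O-alkylate, or may translactonise before the quench.
- The fallback sets out from 8 and comes back at 12. It abandons the polyanion for a fully masked mono-enolate.
- Et3SiOTf and 2,6-lutidine give the bis(triethylsilyl) ether of 8 F5.
- LiN(iPr)2 (1.1 equiv), then 10 at −78 °C, gives the bis(triethylsilyl) ether of 12 F6 with the same trans facial bias.
- Bu4NF buffered with AcOH then gives 12.

## Further compounds
F1 | step 2 | racemic 4-{[4-(benzyloxy)-3-methoxyphenyl](hydroxy)methyl}furan-2(5H)-one | O=C1C=C(CO1)C(O)c1ccc(OCc2ccccc2)c(OC)c1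
F2 | step 2 | 4-[4-(benzyloxy)-3-methoxybenzoyl]furan-2(5H)-one | O=C1C=C(CO1)C(=O)c1ccc(OCc2ccccc2)c(OC)c1
F3 | step 3 | tert-butyldimethylsilyl ether of 5 | O=C1C=C(CO1)[C@@H](O[Si](C)(C)C(C)(C)C)c1ccc(OCc2ccccc2)c(OC)c1
F4 | step 3 | tert-butyldimethylsilyl ether of 6 | O=C1OC[C@@H](C1)[C@@H](O[Si](C)(C)C(C)(C)C)c1ccc(OCc2ccccc2)c(OC)c1
F5 | step 6 | bis(triethylsilyl) ether of 8 | O=C1OC[C@@H]([C@H]1O[Si](CC)(CC)CC)[C@@H](O[Si](CC)(CC)CC)c1ccc(OCc2ccccc2)c(OC)c1
F6 | step 6 | bis(triethylsilyl) ether of 12 | COc1cc(C[C@@]2(O[Si](CC)(CC)CC)C(=O)OC[C@@H]2[C@@H](O[Si](CC)(CC)CC)c2ccc(OCc3ccccc3)c(OC)c2)ccc1OCc1ccccc1
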